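The trap I watched for was reading a stopped run as a fixed yield per unit of second catalyst. You asked me for a quick number on the row below and gave your hunch, and this was my reply.

| flask | substrate | coupling partner | second catalyst | precatalyst | remark | time |
|---|---|---|---|---|---|---|
| gamma | 0.050 M | 0.075 M | 0.17 mM | 7.5 mM | run made earlier |  |
| zeta | 0.050 M | 0.075 M | 2.1 mM | 7.5 mM | run made earlier |  |
| Friday's | 0.050 M | 0.0750 M | 0.30 mM | 7.5 mM |  | 40 h |
| Monday's | 0.050 M | 0.0750 M | 0.60 mM | 7.5 mM |  | 40 h |
| Saturday's | 0.050 M | 0.0750 M | 1.2 mM | 7.5 mM |  | 40 h |
| Sunday's | 0.050 M | 0.0750 M | 2.5 mM | 7.5 mM |  | 40 h |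

| gamma: time / h | gamma: target / % | zeta: time / h | zeta: target / % |
|---|---|---|---|
| 2.50 | 2.2 | 8.00 | 8.7 |
| 5.00 | 3.3 | 15.0 | 6.0 |
| 12.0 | 3.4 | 20.0 | 6.1 |
| 30.0 | 3.4 | 30.0 | 7.0 |

(standard deviation of a reading: 0.5 percentage points)

- the numbers in the tables scatter with a standard deviation of 0.5 percentage points
- a reading or a percentage of target counts all its forms, free or not
- "hardly changes" means that all values lie within two and a half points (for a concentration: within two and a half percent of the largest)

- amount of target at the end, in percent of the substrate charged for Friday's, Monday's, Saturday's, Sunday's, in this order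
- how the row runs (rises all the way / hardly changes / rises, then falls / falls, then rises / falls all the way)

Gamma flattened at 3.40 %, the mean of its readings at 12.0 h and 30.0 h. Zeta read 8.7 % at 8.00 h, higher than at 15.0 h, so I averaged its three later readings to 6.37 %. Between the runs the second catalyst rose 12.4 times, but the plateau rose 1.87 times. A proportion failed there. So I took the gamma plateau as the large term and computed a correction to it, spreading the difference evenly over the 3.63 doublings that separate the two loadings.

That came to 0.82 percentage points. This is the doubling gain, the points of target added at the end by each doubling of the second catalyst, the other charges held as in these runs. It is a reading and carries their scatter.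

My reckoning for 40 h gave 4.07 %, 4.89 %, 5.71 % and 6.57 %. Sunday's charge lay higher than zeta's, so that figure stood outside the two runs.

Your forecast differed from mine. It said 5.5 %, 8.5 %, 9.5 % and 7.5 %, with the row rises, then falls, on the ground that “high loading brings an opposing effect”.

The flasks gave 3.93 %, 4.68 %, 5.51 % and 6.79 %, and the row rises all the way.

    substrate + free catalyst ⇌ free catalyst + intermediate (K = 0.780, k = 1.27 /M/min)
    coupling partner + second catalyst + intermediate → second catalyst + target (k = 156 /M²/min)
    coupling partner + precatalyst → free catalyst + spent reagent (k = 0.0510 /M/min)
    second catalyst + target ⇌ idle complex (K = 424 /M, k = 0.210 /M/min)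
    target + free catalyst ⇌ isomer of the product + free catalyst, rate k5*[free catalyst]*[target] forward; the back reaction follows from the equilibrium constant (K = 20.9, k = 4.16 /M/min)

The forecast fell from 9.5 % to 7.5 % at the top, while Sunday's flask stood highest in the row. Friday's and Sunday's charges lay 3.06 doublings apart, so the doubling gain of 0.82 points came to 2.5 points between them, and those flasks differed by 2.9 points. In Friday's flask the making of intermediate had half of its turnover done by 4.48 h, and the making of target had 76 % done by 20.0 h. While free catalyst stood at 96.2 % at 20.0 h, Friday's target went on to isomer of the product, and at 40.0 h that flask held 71.3 % isomer against 3.93 % target.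

(The numbers in the tables were generated by integration from invented constants; noise was put on by code.)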